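**Retrosynthetic overview**
1. Target 14 comes from the achiral penta-Alloc enol carbonate 13. One palladium/PHOX decarboxylative protonation sets C3 and frees all four phenols in the last step.
2. 13 comes from racemic 12. The C3–C1' bond of 12 is made by fluoride-promoted palladium arylation of the enol silane 6 with the ring B bromide 10.
3. 6 comes from the monocyclic chloroketone 3. Ring C and a temporary 1,3,2-dioxasilin ring (O5–Si–O4) are closed together in one flask.
4. 3 comes from 2-methylphloroglucinol and 3-chloropropanoic acid. 10 comes from 4-bromoresorcinol and geraniol.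
5. Ring order: rings A and B are bought. Ring C and the silicon ring form together. The silicon ring is opened again in the arylation step.

Assumption: the (S)-ligand with Meldrum's acid is taken to give the (R)-ketone; the first run is checked by CD and optical rotation, and the equally available (R)-ligand is used if the sense is opposite.

**Step 1**
Reactants: 1 2-methylbenzene-1,3,5-triol; 2 3-chloropropanoic acid
Product: 3 3-chloro-1-(2,4,6-trihydroxy-3-methylphenyl)propan-1-one
Conditions: CF3SO3H (neat), 80 °C, 1 h
Reagents that add atoms: none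
Why: Friedel–Crafts acylation by the activated acid, in which the two free ring positions of 1 are equivalent so only one aryl ketone can form, the primary chloride survives, and no stereocentre is made.

**Step 2**
Reactants: 3 3-chloro-1-(2,4,6-trihydroxy-3-methylphenyl)propan-1-one
Product: 6 4,5-O-diisopropylsilylene-bridged 7-TBSO-6-methyl-2H-chromen-4-ol enol ether, via 5,7-dihydroxy-6-methylchroman-4-one 4 (not isolated), via 7-O-TBS chromanone 5 (not isolated)
Conditions: Et3N, MeCN, 40 °C; then TBSCl (1.05 equiv), 0 °C; then i-Pr2Si(OTf)2 (1.1 equiv), Et3N, 0 °C to rt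
Reagents that add atoms: tert-butyldimethylsilyl chloride CC(C)(C)[Si](C)(C)Cl; diisopropylsilyl bis(trifluoromethanesulfonate) CC(C)[Si](OS(=O)(=O)C(F)(F)F)(OS(=O)(=O)C(F)(F)F)C(C)C
Why: Proposed new method: Et3N closes ring C (E1cB then 6-endo oxa-Michael, the known base cyclisation of 3-chloro-2'-hydroxypropiophenones) through the ortho-OH flanked by H, because the ortho-OH next to the methyl group is held in the hydrogen bond to C=O, which puts the methyl at C6; TBSCl then takes the only unchelated phenol (O7), and the silyl bis(triflate) binds O5 and silylates the peri carbonyl oxygen intramolecularly while Et3N removes H3 (closest known types: R3SiOTf/Et3N soft enolisation and silylene protection of 1,3-related O,O pairs), so two rings close in one flask and no stereocentre is made.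

**Step 3**
Reactants: 7 4-bromobenzene-1,3-diol; 8 geraniol
Product: 9 4-bromo-6-[(2E)-3,7-dimethylocta-2,6-dienyl]benzene-1,3-diol
Conditions: acidic Al2O3, 1,2-dichloroethane, reflux
Reagents that add atoms: none
Why: Surface-templated ortho-selective Friedel–Crafts allylation of a free phenol by an allylic alcohol, in which C6 (ortho to one OH, para to the other) is the most nucleophilic unhindered site, attack at the primary terminus keeps the E-alkene, the mild surface acid limits chroman formation, and no stereocentre is made.

**Step 4**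
Reactants: 9 4-bromo-6-geranylbenzene-1,3-diol
Product: 10 1-bromo-2,4-bis(tert-butyldimethylsilyloxy)-5-geranylbenzene
Conditions: TBSCl (2.4 equiv), imidazole, DMF, rt
Reagents that add atoms: tert-butyldimethylsilyl chloride CC(C)(C)[Si](C)(C)Cl
Why: Standard imidazole-promoted phenol silylation, which leaves the alkenes and the bromide untouched and gives groups that fluoride removes later without acid.

**Step 5**
Reactants: 6 silylene-bridged enol ether; 10 ring B bromide
Product: 12 racemic 5,7,2',4'-tetrahydroxy-6-methyl-5'-geranylisoflavanone, via silylated racemic isoflavanone 11 (not isolated)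
Conditions: Pd(dba)2 (5 mol %), P(t-Bu)3 (10 mol %), ZnF2 (0.6 equiv), CsF (0.4 equiv), DMF, 80 °C; then Bu4NF (5 equiv), AcOH (5 equiv), THF, 0 °C to rt
Reagents that add atoms: none
Why: Proposed new method: fluoride attack on the silylene releases a zinc enolate under nearly neutral conditions, which transmetalates to the arylpalladium bromide from 10 and reductively eliminates (closest known type: ZnF2/CsF-promoted palladium α-arylation of trimethylsilyl enol ethers), so the alkoxide bases that ring-open chromanones are avoided; C3 is formed racemic on purpose and buffered fluoride then strips all silicon.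

**Step 6**
Reactants: 12 racemic isoflavanone
Product: 13 penta-Alloc enol carbonate (C3=C4 with allyl carbonates on O4 O5 O7 O2' O4')
Conditions: KN(SiMe3)2 (5.5 equiv), allyl chloroformate (6 equiv), THF, −78 °C to 0 °C, inverse addition
Reagents that add atoms: allyl chloroformate C=CCOC(=O)Cl
Why: Exhaustive O-acylation, in which the four phenoxides and the oxygen of the hindered α-aryl potassium enolate are trapped at low temperature before E1cB opening of ring C competes, and the racemic C3 centre is erased to give an achiral enol carbonate.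

**Step 7**
Reactants: 13 penta-Alloc enol carbonate
Product: 14 (3R)-5,7,2',4'-tetrahydroxy-6-methyl-5'-geranylisoflavanone
Conditions: Pd2(dba)3 (5 mol %), (S)-t-BuPHOX (12.5 mol %), Meldrum's acid (7 equiv), 1,4-dioxane, 25–40 °C
Reagents that add atoms: none
Why: Palladium-catalysed decarboxylative asymmetric protonation, in which zerovalent palladium ionises all five allyl carbonates and Meldrum's acid (far more acidic than the freed phenols) scavenges the allyl groups and protonates the PHOX-bound palladium enolate on one face; this reaction type is proven on isoflavanone enolates, so C3 is set as R in the final nearly neutral step and is not exposed to base afterwards.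

**Compound list**
1 | 2-methylbenzene-1,3,5-triol | Cc1c(O)cc(O)cc1O | starting material
2 | 3-chloropropanoic acid | OC(=O)CCCl | starting material
3 | 3-chloro-1-(2,4,6-trihydroxy-3-methylphenyl)propan-1-one | Cc1c(O)cc(O)c(C(=O)CCCl)c1O | intermediate
4 | 5,7-dihydroxy-6-methylchroman-4-one | Cc1c(O)cc2OCCC(=O)c2c1O | intermediate
5 | 7-(tert-butyldimethylsilyloxy)-5-hydroxy-6-methylchroman-4-one | Cc1c(O[Si](C)(C)C(C)(C)C)cc2OCCC(=O)c2c1O | intermediate
6 | 4,5-O-diisopropylsilylene-bridged 7-TBSO-6-methyl-2H-chromen-4-ol enol ether | CC(C)[Si]1(C(C)C)OC2=CCOc3cc(O[Si](C)(C)C(C)(C)C)c(C)c(O1)c23 | intermediate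
7 | 4-bromobenzene-1,3-diol | Oc1ccc(Br)c(O)c1 | starting material
8 | geraniol, (2E)-3,7-dimethylocta-2,6-dien-1-ol | CC(C)=CCC/C(C)=C/CO | starting material
9 | 4-bromo-6-[(2E)-3,7-dimethylocta-2,6-dienyl]benzene-1,3-diol | CC(C)=CCC/C(C)=C/Cc1cc(Br)c(O)cc1O | intermediate
10 | 1-bromo-2,4-bis(tert-butyldimethylsilyloxy)-5-[(2E)-geranyl]benzene | CC(C)=CCC/C(C)=C/Cc1cc(Br)c(O[Si](C)(C)C(C)(C)C)cc1O[Si](C)(C)C(C)(C)C | intermediate
11 | racemic 5-O-(fluorodiisopropylsilyl)-7,2',4'-tris-O-TBS isoflavanone | CC(C)=CCC/C(C)=C/Cc1cc(C2COc3cc(O[Si](C)(C)C(C)(C)C)c(C)c(O[Si](F)(C(C)C)C(C)C)c3C2=O)c(O[Si](C)(C)C(C)(C)C)cc1O[Si](C)(C)C(C)(C)C | intermediate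
12 | racemic 5,7,2',4'-tetrahydroxy-6-methyl-5'-geranylisoflavanone | CC(C)=CCC/C(C)=C/Cc1cc(C2COc3cc(O)c(C)c(O)c3C2=O)c(O)cc1O | intermediate
13 | penta-Alloc enol carbonate of 12 (achiral, C3=C4) | CC(C)=CCC/C(C)=C/Cc1cc(C2=C(OC(=O)OCC=C)c3c(OC(=O)OCC=C)c(C)c(OC(=O)OCC=C)cc3OC2)c(OC(=O)OCC=C)cc1OC(=O)OCC=C | intermediate
14 | (3R)-5,7,2',4'-tetrahydroxy-6-methyl-5'-geranylisoflavanone | CC(C)=CCC/C(C)=C/Cc1cc([C@@H]2COc3cc(O)c(C)c(O)c3C2=O)c(O)cc1O | target

Total step count: 7.
Longest linear sequence: 5 (steps 1, 2, 5, 6, 7 or steps 3, 4, 5, 6, 7).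

**Steps most likely to fail**

**Step 2.** The risks are the 6-methyl versus 8-methyl regiochemistry of ring closure and the closure of the silicon ring.
- The fallback reverses the bond order and sets out from 1 and 2.
- The only unhindered phenoxide of 1 is O-alkylated with 2 (aqueous NaOH, reflux) to give 3-(3,5-dihydroxy-4-methylphenoxy)propanoic acid F1.
- Ring C is then closed by intramolecular Friedel–Crafts acylation (P2O5 in MeSO3H, rt). Both ortho positions of the ether are equivalent, so only the 6-methyl isomer can form.
- The sequence comes back to the route at 4, which is silylated as in step 2.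

**Step 5.** The risk is coupling the hindered ortho-silyloxy aryl bromide with the silylene enol ether.
- The fallback makes the C3–C1' bond on an open chain and closes ring C last. It sets out from 1 and 10.
- 1 is acetylated (AcOH, BF3·OEt2, 80 °C) to 1-(2,4,6-trihydroxy-3-methylphenyl)ethanone F2.
- F2 is silylated (TBSOTf, 2,6-lutidine) to 1-[2,4,6-tris(tert-butyldimethylsilyloxy)-3-methylphenyl]ethanone F3.
- The unhindered methyl ketone enolate of F3 is arylated with 10 (Pd2(dba)3, XPhos, K3PO4, toluene, 80 °C) to the penta-TBS deoxybenzoin F4.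
- Bu4NF/AcOH gives the free deoxybenzoin F5.
- Paraformaldehyde with Et2NH (Mannich reaction, elimination, oxa-Michael closure) brings the sequence back to the route at 12.

**Step 7.** The risks are the ee in the presence of four freed phenols and slow cleavage of the aryl carbonates.
- The fallback replaces the palladium enolate by organocatalytic protonation of an enol silane and sets out from 12.
- Me3SiOTf/Et3N gives the pentakis(trimethylsilyl) enol silane F6.
- F6 is protonated at C3 with a BINOL-derived chiral N-triflyl thiophosphoramide (5 mol %) and MeOH in toluene at low temperature.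
- The aryl trimethylsilyl ethers fall off on citric acid/MeOH work-up, and the sequence comes back to the route at 14.

**Further compounds**
F1 | step 2 | 3-(3,5-dihydroxy-4-methylphenoxy)propanoic acid | Cc1c(O)cc(OCCC(=O)O)cc1O
F2 | step 5 | 1-(2,4,6-trihydroxy-3-methylphenyl)ethanone | CC(=O)c1c(O)cc(O)c(C)c1O
F3 | step 5 | 1-[2,4,6-tris(tert-butyldimethylsilyloxy)-3-methylphenyl]ethanone | CC(=O)c1c(O[Si](C)(C)C(C)(C)C)cc(O[Si](C)(C)C(C)(C)C)c(C)c1O[Si](C)(C)C(C)(C)C
F4 | step 5 | penta-TBS deoxybenzoin | CC(C)=CCC/C(C)=C/Cc1cc(CC(=O)c2c(O[Si](C)(C)C(C)(C)C)cc(O[Si](C)(C)C(C)(C)C)c(C)c2O[Si](C)(C)C(C)(C)C)c(O[Si](C)(C)C(C)(C)C)cc1O[Si](C)(C)C(C)(C)C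
F5 | step 5 | 2-(2,4-dihydroxy-5-geranylphenyl)-1-(2,4,6-trihydroxy-3-methylphenyl)ethanone | CC(C)=CCC/C(C)=C/Cc1cc(CC(=O)c2c(O)cc(O)c(C)c2O)c(O)cc1O
F6 | step 7 | pentakis(trimethylsilyl) enol silane of 12 | CC(C)=CCC/C(C)=C/Cc1cc(C2=C(O[Si](C)(C)C)c3c(O[Si](C)(C)C)c(C)c(O[Si](C)(C)C)cc3OC2)c(O[Si](C)(C)C)cc1O[Si](C)(C)C
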